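**Overview**

1. The retrosynthesis first cuts the interflavan bond between C4 of the upper ring C and C6 of the lower ring A. It then cuts the C3–O and C4–O bonds of each half (an oxirane in the upper unit, a cis-diol in the lower one) back to one (2S)-2-aryl-2H-chromene, and last the C2–aryl bond back to 7-hydroxychromone and an arylboronic acid.
2. Enabling feature: the upper C4 carries, cis to the C3 hydroxyl, carbon C6 of the lower ring A, which is ortho to the free 7-OH. One boron atom can span the chain O–C3–C4–C6–C7–O, so C6 can be delivered to C4 of a 3,4-epoxide from a borate held on the C3 oxygen.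
3. Forward order: ring C is bought as the chromone and ring B is added at C2. The flavanone is reduced and dehydrated to the flavene, which is divided into a phenolic nucleophile (dihydroxylation, protection) and an epoxide electrophile. The halves are joined through C4–C6 and deprotected.
4. Stereochemistry: both C2 centres come from one ligand-controlled conjugate addition. Lower C3/C4 (OsO4) and upper C3 (dimethyldioxirane) arise by addition anti to the 2-aryl group, and upper C4 by boron-tethered delivery syn to the C3 oxygen.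
5. Because both halves descend from the same flavene, most of any minor enantiomer should end up in a separable diastereomer of the dimer.

Key step: step 9

Assumption: the (S)-tert-butyl pyridine-oxazoline ligand is taken to give 2R flavanones, so the (R)-ligand is specified for the 2S series; if the sense is the opposite, only the ligand enantiomer is exchanged.

**Route**

Step 1
Reactants: 1 7-hydroxy-4H-chromen-4-one
Product: 2 7-(triisopropylsilyloxy)-4H-chromen-4-one
Conditions: TIPSCl, imidazole, DMF, rt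
Reagents that add atoms: triisopropylsilyl chloride CC(C)[Si](Cl)(C(C)C)C(C)C
Why: Routine silylation of a phenol gives the only aryl silyl ether of the route, which can later be cleaved beside alkyl silyl and benzyl ethers.

Step 2
Reactants: 2 7-(triisopropylsilyloxy)-4H-chromen-4-one; 3 3,4-bis(benzyloxy)phenylboronic acid
Product: 4 (2S)-2-[3,4-bis(benzyloxy)phenyl]-7-(triisopropylsilyloxy)chroman-4-one
Conditions: Pd(OCOCF3)2 (5 mol %), (R)-4-tert-butyl-2-(pyridin-2-yl)-4,5-dihydrooxazole (6 mol %), NH4PF6 (30 mol %), H2O (5 equiv), ClCH2CH2Cl, 60 °C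
Reagents that add atoms: none
Why: Enantioselective conjugate addition of an arylboronic acid to a chromone under cationic divalent palladium and a pyridine-oxazoline ligand (aryl insertion into C2=C3, protonolysis of the palladium enolate); the tert-butyl group of the ligand selects the enone face and sets C2 as S, and the base-free medium avoids retro-oxa-Michael opening and racemisation of the flavanone.

Step 3
Reactants: 4 (2S)-2-[3,4-bis(benzyloxy)phenyl]-7-(triisopropylsilyloxy)chroman-4-one
Product: 5 (2S,4S)-2-[3,4-bis(benzyloxy)phenyl]-7-(triisopropylsilyloxy)chroman-4-ol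
Conditions: NaBH4, THF–MeOH, 0 °C
Reagents that add atoms: none
Why: Borohydride reduction of the aryl ketone, with hydride entering opposite the 2-aryl group, should give mainly the 2,4-cis alcohol; the C4 configuration is of no consequence because it is removed in step 4.

Step 4
Reactants: 5 (2S,4S)-2-[3,4-bis(benzyloxy)phenyl]-7-(triisopropylsilyloxy)chroman-4-ol
Product: 7 (2S)-2-[3,4-bis(benzyloxy)phenyl]-7-(triisopropylsilyloxy)-2H-chromene, via flavan-4-yl mesylate 6 (not isolated)
Conditions: MsCl, Et3N, CH2Cl2, 0 °C to rt, light excluded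
Reagents that add atoms: none
Why: Mesylation of the para-silyloxy benzylic alcohol followed by amine-mediated elimination toward C3 (the only β-hydrogens) gives the conjugated chromene without strong base, acid or heat, so C2 is untouched.

Step 5
Reactants: 7 (2S)-2-[3,4-bis(benzyloxy)phenyl]-7-(triisopropylsilyloxy)-2H-chromene
Product: 8 (2R,3S,4S)-2-[3,4-bis(benzyloxy)phenyl]-7-(triisopropylsilyloxy)chromane-3,4-diol
Conditions: OsO4 (cat.), N-methylmorpholine N-oxide, acetone–H2O, 0 °C to rt
Reagents that add atoms: N-methylmorpholine N-oxide C[N+]1([O-])CCOCC1; water O; osmium tetroxide O=[Os](=O)(=O)=O (catalytic carrier of the oxygen atoms)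
Why: Catalytic syn dihydroxylation of the cyclic styrene by OsO4 on the face away from the C2 aryl group sets lower C3 and C4 as the 2,3-trans-3,4-cis diol.

Step 6
Reactants: 8 (2R,3S,4S)-2-[3,4-bis(benzyloxy)phenyl]-7-(triisopropylsilyloxy)chromane-3,4-diol
Product: 9 (2R)-2,3-trans-3,4-cis-2-[3,4-bis(benzyloxy)phenyl]-3,4-bis(tert-butyldimethylsilyloxy)-7-(triisopropylsilyloxy)chromane
Conditions: TBSOTf, 2,6-lutidine, CH2Cl2, −78 to 0 °C
Reagents that add atoms: tert-butyldimethylsilyl triflate CC(C)(C)[Si](C)(C)OS(=O)(=O)C(F)(F)F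
Why: Silyl triflate with a hindered pyridine base silylates both secondary alcohols, including the crowded benzylic one, so that the lower C4 oxygen can no longer leave as the flavan-4-yl cation.

Step 7
Reactants: 9 (2R)-2,3-trans-3,4-cis-2-[3,4-bis(benzyloxy)phenyl]-3,4-bis(tert-butyldimethylsilyloxy)-7-(triisopropylsilyloxy)chromane
Product: 10 (2R)-2,3-trans-3,4-cis-2-[3,4-bis(benzyloxy)phenyl]-3,4-bis(tert-butyldimethylsilyloxy)chroman-7-ol
Conditions: TBAF (1.1 equiv), AcOH (1.1 equiv), THF, 0 °C
Reagents that add atoms: none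
Why: Fluoride cleaves an aryl silyl ether much faster than hindered secondary alkyl silyl ethers, and the acetic acid buffer keeps the phenol protonated so that it cannot expel the para-benzylic silyloxy group as a quinone methide.

Step 8
Reactants: 7 (2S)-2-[3,4-bis(benzyloxy)phenyl]-7-(triisopropylsilyloxy)-2H-chromene
Product: 11 (2R)-2-[3,4-bis(benzyloxy)phenyl]-3,4-epoxy-7-(triisopropylsilyloxy)chromane (oxirane trans to the 2-aryl group)
Conditions: dimethyldioxirane (acetone solution), CH2Cl2, −40 °C; evaporated below 0 °C and used at once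
Reagents that add atoms: dimethyldioxirane CC1(C)OO1
Why: Concerted, neutral oxygen transfer from the dioxirane to the electron-rich styrene double bond on the face anti to the 2-aryl group sets upper C3, and acetone as the only by-product spares the acid-labile oxirane.

Step 9
Reactants: 11 (2R)-2-[3,4-bis(benzyloxy)phenyl]-3,4-epoxy-7-(triisopropylsilyloxy)chromane; 10 (2R)-2,3-trans-3,4-cis-2-[3,4-bis(benzyloxy)phenyl]-3,4-bis(tert-butyldimethylsilyloxy)chroman-7-ol
Product: 14 protected fisetinidol-(4β→6)-leucofisetinidin (upper 7-O-TIPS; lower 3,4-bis-O-TBS; 3',4'-di-O-benzyl in both units), via tris(aryloxy)borane 12 (not isolated), via cyclic borate ester 13 (not isolated)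
Conditions: 10 (3.0 equiv), BH3·SMe2 (1.0 equiv), CH2Cl2, rt, volatiles removed; then 11 (1.0 equiv), CH2Cl2, −78 to −20 °C; aq. NaHCO3; surplus 10 recovered
Reagents that add atoms: none
Why: The boron of triaryl borate 12 binds the oxirane oxygen of 11 and the C4–O bond ionises to a benzylic cation (stabilised by O1 and the para 7-silyloxy group) that stays paired with the borate now on the C3 oxygen; one aryloxy ligand attacks C4 through its ortho carbon C6 in a seven-membered array (C4, C3, O, B, O, C7, C6), and proton loss to a departing aryloxide gives cyclic borate 13, which aqueous work-up hydrolyses to 14. This is the boron-tethered, syn- and ortho-selective Friedel–Crafts alkylation of phenols by benzylic epoxides such as 2H-chromene oxides via triaryl borates, applied to a flavene oxide and a flavanyl phenol. No ring of the product is closed; only the transient seven-membered borate ring forms, and it is lost on work-up. The new stereocentre, upper C4, is controlled by the tether: the aryl carbon can reach C4 only on the face the epoxide oxygen occupied, giving the 3,4-cis, 2,4-trans arrangement. The step needs syn over anti attack (secured by the B–O–C3 tether), C- over O-alkylation and C6 over C8 (C6 is ortho to the boron-bound oxygen, para to O1 and unflanked, whereas C8 lies between two oxygens), and cross- over self-coupling (the lower C4 oxygen is silylated and the phenol oxygen sits on boron). Two of the three aryloxy ligands are not transferred and return as 10.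

Step 10
Reactants: 14 protected fisetinidol-(4β→6)-leucofisetinidin
Product: 15 upper 7-O-TIPS lower 3,4-bis-O-TBS fisetinidol-(4β→6)-leucofisetinidin
Conditions: H2 (1 atm), Pd(OH)2/C, EtOAc–THF, rt
Reagents that add atoms: none
Why: Hydrogenolysis of the four aryl benzyl ethers in a neutral aprotic medium should leave the silyl ethers intact, and the lower benzylic C4–O bond is kept silylated at this stage to shield it from reductive cleavage.

Step 11
Reactants: 15 upper 7-O-TIPS lower 3,4-bis-O-TBS fisetinidol-(4β→6)-leucofisetinidin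
Product: 16 fisetinidol-(4β→6)-(2R,3S,4S)-leucofisetinidin
Conditions: Et3N·3HF, THF, rt, argon
Reagents that add atoms: none
Why: Fluoride desilylation with the nearly neutral amine–hydrogen fluoride complex removes the aryl TIPS and both secondary TBS ethers without acid strong enough to ionise the benzylic C4–OH of the lower unit and without base that would promote catechol oxidation.

**Compound list**

1 | 7-hydroxy-4H-chromen-4-one (7-hydroxychromone) | O=c1ccoc2cc(O)ccc12 | starting material
2 | 7-(triisopropylsilyloxy)-4H-chromen-4-one | CC(C)[Si](C(C)C)(C(C)C)Oc1ccc2c(c1)occc2=O | intermediate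
3 | 3,4-bis(benzyloxy)phenylboronic acid | OB(O)c1ccc(OCc2ccccc2)c(OCc2ccccc2)c1 | starting material
4 | (2S)-2-[3,4-bis(benzyloxy)phenyl]-7-(triisopropylsilyloxy)chroman-4-one | CC(C)[Si](C(C)C)(C(C)C)Oc1ccc2c(c1)O[C@H](c1ccc(OCc3ccccc3)c(OCc3ccccc3)c1)CC2=O | intermediate
5 | (2S,4S)-2-[3,4-bis(benzyloxy)phenyl]-7-(triisopropylsilyloxy)chroman-4-ol (2,4-cis) | CC(C)[Si](C(C)C)(C(C)C)Oc1ccc2c(c1)O[C@H](c1ccc(OCc3ccccc3)c(OCc3ccccc3)c1)C[C@@H]2O | intermediate
6 | 4-O-methanesulfonate of 5 (not isolated) | CC(C)[Si](C(C)C)(C(C)C)Oc1ccc2c(c1)O[C@H](c1ccc(OCc3ccccc3)c(OCc3ccccc3)c1)C[C@@H]2OS(C)(=O)=O | intermediate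
7 | (2S)-2-[3,4-bis(benzyloxy)phenyl]-7-(triisopropylsilyloxy)-2H-chromene | CC(C)[Si](C(C)C)(C(C)C)Oc1ccc2c(c1)O[C@H](c1ccc(OCc3ccccc3)c(OCc3ccccc3)c1)C=C2 | intermediate
8 | (2R,3S,4S)-2-[3,4-bis(benzyloxy)phenyl]-7-(triisopropylsilyloxy)chromane-3,4-diol (2,3-trans-3,4-cis) | CC(C)[Si](C(C)C)(C(C)C)Oc1ccc2c(c1)O[C@H](c1ccc(OCc3ccccc3)c(OCc3ccccc3)c1)[C@@H](O)[C@H]2O | intermediate
9 | (2R)-2,3-trans-3,4-cis-2-[3,4-bis(benzyloxy)phenyl]-3,4-bis(tert-butyldimethylsilyloxy)-7-(triisopropylsilyloxy)chromane | CC(C)[Si](C(C)C)(C(C)C)Oc1ccc2c(c1)O[C@H](c1ccc(OCc3ccccc3)c(OCc3ccccc3)c1)[C@@H](O[Si](C)(C)C(C)(C)C)[C@H]2O[Si](C)(C)C(C)(C)C | intermediate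
10 | (2R)-2,3-trans-3,4-cis-2-[3,4-bis(benzyloxy)phenyl]-3,4-bis(tert-butyldimethylsilyloxy)chroman-7-ol | Oc1ccc2c(c1)O[C@H](c1ccc(OCc3ccccc3)c(OCc3ccccc3)c1)[C@@H](O[Si](C)(C)C(C)(C)C)[C@H]2O[Si](C)(C)C(C)(C)C | intermediate
11 | (2R)-2-[3,4-bis(benzyloxy)phenyl]-3,4-epoxy-7-(triisopropylsilyloxy)chromane, oxirane on the face opposite the 2-aryl group | CC(C)[Si](C(C)C)(C(C)C)Oc1ccc2c(c1)O[C@H](c1ccc(OCc3ccccc3)c(OCc3ccccc3)c1)[C@@H]4[C@H]2O4 | intermediate
12 | tris(aryloxy)borane formed from three molecules of 10 through their 7-oxygens (not isolated) | B(Oc1ccc2c(c1)O[C@H](c1ccc(OCc3ccccc3)c(OCc3ccccc3)c1)[C@@H](O[Si](C)(C)C(C)(C)C)[C@H]2O[Si](C)(C)C(C)(C)C)(Oc1ccc2c(c1)O[C@H](c1ccc(OCc3ccccc3)c(OCc3ccccc3)c1)[C@@H](O[Si](C)(C)C(C)(C)C)[C@H]2O[Si](C)(C)C(C)(C)C)Oc1ccc2c(c1)O[C@H](c1ccc(OCc3ccccc3)c(OCc3ccccc3)c1)[C@@H](O[Si](C)(C)C(C)(C)C)[C@H]2O[Si](C)(C)C(C)(C)C | intermediate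
13 | cyclic borate ester of 14: boron bridges the upper C3 oxygen and the lower C7 oxygen (seven-membered ring) and keeps one aryloxy ligand derived from 10 (not isolated) | CC(C)[Si](C(C)C)(C(C)C)Oc1ccc2c(c1)O[C@H](c1ccc(OCc3ccccc3)c(OCc3ccccc3)c1)[C@@H](OB(Oc1ccc6c(c1)O[C@H](c1ccc(OCc3ccccc3)c(OCc3ccccc3)c1)[C@@H](O[Si](C)(C)C(C)(C)C)[C@H]6O[Si](C)(C)C(C)(C)C)O5)[C@H]2c1cc2c(cc15)O[C@H](c1ccc(OCc3ccccc3)c(OCc3ccccc3)c1)[C@@H](O[Si](C)(C)C(C)(C)C)[C@H]2O[Si](C)(C)C(C)(C)C | intermediate
14 | protected fisetinidol-(4β→6)-leucofisetinidin: both units (2R)-2,3-trans-3,4-cis; upper unit 7-O-TIPS with free 3-OH; lower unit 3,4-bis-O-TBS with free 7-OH; 3',4'-di-O-benzyl in both | CC(C)[Si](C(C)C)(C(C)C)Oc1ccc2c(c1)O[C@H](c1ccc(OCc3ccccc3)c(OCc3ccccc3)c1)[C@@H](O)[C@H]2c1cc2c(cc1O)O[C@H](c1ccc(OCc3ccccc3)c(OCc3ccccc3)c1)[C@@H](O[Si](C)(C)C(C)(C)C)[C@H]2O[Si](C)(C)C(C)(C)C | intermediate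
15 | debenzylated biflavanoid: as 14 with all four catechol hydroxyls free (upper 7-O-TIPS, lower 3,4-bis-O-TBS retained) | CC(C)[Si](C(C)C)(C(C)C)Oc1ccc2c(c1)O[C@H](c1ccc(O)c(O)c1)[C@@H](O)[C@H]2c1cc2c(cc1O)O[C@H](c1ccc(O)c(O)c1)[C@@H](O[Si](C)(C)C(C)(C)C)[C@H]2O[Si](C)(C)C(C)(C)C | intermediate
16 | fisetinidol-(4β→6)-(2R,3S,4S)-leucofisetinidin; upper unit (2R,3S,4S), lower unit (2R,3S,4S), both 2,3-trans-3,4-cis | Oc1ccc2c(c1)O[C@H](c1ccc(O)c(O)c1)[C@@H](O)[C@H]2c1cc2c(cc1O)O[C@H](c1ccc(O)c(O)c1)[C@@H](O)[C@H]2O | target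

**Step count and weak points**

Total step count: 11. Longest linear sequence: 10 steps (steps 1–7, then 9–11, from 7-hydroxychromone); step 8 is the one-step side branch from flavene 7.

Steps most likely to fail:

Step 9. The aryloxy ligand may be delivered through its oxygen (five-membered transfer to C4) instead of through C6. The ion pair may collapse by hydride shift to the flavan-3-one (Meinwald rearrangement). Facial control may be lost if the cation leaves the ion pair. The fallback gives up the tether for the classical untethered flavan-4-yl cation coupling. It sets out from diol 8, which ionises at C4 under Lewis acid, and phenol 10, combined with BF3·OEt2 in CH2Cl2 at −78 to −40 °C. C6 of 10 would capture the cation from either face, so 14 would form together with its upper C4 epimer, the 3,4-trans (4α→6) biflavanoid F1. F1 is expected to predominate and would be removed by chromatography, so this path trades selectivity for reliability. It rejoins the route at 14.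

Step 8. Because C4 is para to the silyloxy donor, the oxirane may open or rearrange (attack by adventitious water, hydride shift) while it is formed or concentrated. The fallback weakens that donor before the oxidation. From flavene 7, TBAF/AcOH would give (2S)-2-[3,4-bis(benzyloxy)phenyl]-2H-chromen-7-ol F2, and benzyl chloroformate with pyridine its benzyl carbonate F3. Dimethyldioxirane would then give the 2,3-trans epoxide F4, which is electronically close to a parent 2H-chromene oxide and should tolerate handling. Coupling with borate 12 as in step 9 would lead through the cyclic borate ester F5 to the carbonate-protected biflavanoid F6. Hydrogenolysis as in step 10 would remove the carbonate together with the benzyl ethers to give the lower 3,4-bis-O-TBS biflavanoid F7. Fluoride as in step 11 would then return the path to the route at target 16.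

Step 2. Protodeboronation of the electron-rich boronic acid may outrun insertion, or the enantioselectivity may be too low, and every stereocentre of the target depends on this step. The fallback replaces enantioselective C–C bond formation by kinetic resolution. From 2 and 3, the same addition with Pd(OCOCF3)2 and achiral 2,2'-bipyridine would give the racemic flavanone F8. Asymmetric transfer hydrogenation with RuCl[(S,S)-TsDPEN](p-cymene) and HCO2H/Et3N, stopped near half conversion, should reduce the 2S enantiomer selectively to the cis alcohol and leave the 2R ketone behind. The path rejoins the route at 5.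

Further compounds
F1 | step 9 | upper C4 epimer of 14, the 2,3-trans-3,4-trans (4α→6) protected biflavanoid | CC(C)[Si](C(C)C)(C(C)C)Oc1ccc2c(c1)O[C@H](c1ccc(OCc3ccccc3)c(OCc3ccccc3)c1)[C@@H](O)[C@@H]2c1cc2c(cc1O)O[C@H](c1ccc(OCc3ccccc3)c(OCc3ccccc3)c1)[C@@H](O[Si](C)(C)C(C)(C)C)[C@H]2O[Si](C)(C)C(C)(C)C
F2 | step 8 | (2S)-2-[3,4-bis(benzyloxy)phenyl]-2H-chromen-7-ol | Oc1ccc2c(c1)O[C@H](c1ccc(OCc3ccccc3)c(OCc3ccccc3)c1)C=C2
F3 | step 8 | benzyl (2S)-2-[3,4-bis(benzyloxy)phenyl]-2H-chromen-7-yl carbonate | O=C(OCc1ccccc1)Oc1ccc2c(c1)O[C@H](c1ccc(OCc3ccccc3)c(OCc3ccccc3)c1)C=C2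
F4 | step 8 | benzyl carbonate analogue of 11 (oxirane trans to the 2-aryl group) | O=C(OCc1ccccc1)Oc1ccc2c(c1)O[C@H](c1ccc(OCc3ccccc3)c(OCc3ccccc3)c1)[C@@H]4[C@H]2O4
F5 | step 8 | benzyl carbonate analogue of cyclic borate ester 13 | O=C(OCc1ccccc1)Oc1ccc2c(c1)O[C@H](c1ccc(OCc3ccccc3)c(OCc3ccccc3)c1)[C@@H](OB(Oc1ccc6c(c1)O[C@H](c1ccc(OCc3ccccc3)c(OCc3ccccc3)c1)[C@@H](O[Si](C)(C)C(C)(C)C)[C@H]6O[Si](C)(C)C(C)(C)C)O5)[C@H]2c1cc2c(cc15)O[C@H](c1ccc(OCc3ccccc3)c(OCc3ccccc3)c1)[C@@H](O[Si](C)(C)C(C)(C)C)[C@H]2O[Si](C)(C)C(C)(C)C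
F6 | step 8 | benzyl carbonate analogue of 14 (upper 7-O-benzyloxycarbonyl) | O=C(OCc1ccccc1)Oc1ccc2c(c1)O[C@H](c1ccc(OCc3ccccc3)c(OCc3ccccc3)c1)[C@@H](O)[C@H]2c1cc2c(cc1O)O[C@H](c1ccc(OCc3ccccc3)c(OCc3ccccc3)c1)[C@@H](O[Si](C)(C)C(C)(C)C)[C@H]2O[Si](C)(C)C(C)(C)C
F7 | step 8 | lower 3,4-bis-O-TBS fisetinidol-(4β→6)-leucofisetinidin (all phenols free) | Oc1ccc2c(c1)O[C@H](c1ccc(O)c(O)c1)[C@@H](O)[C@H]2c1cc2c(cc1O)O[C@H](c1ccc(O)c(O)c1)[C@@H](O[Si](C)(C)C(C)(C)C)[C@H]2O[Si](C)(C)C(C)(C)C
F8 | step 2 | racemic 2-[3,4-bis(benzyloxy)phenyl]-7-(triisopropylsilyloxy)chroman-4-one | CC(C)[Si](C(C)C)(C(C)C)Oc1ccc2c(c1)OC(c1ccc(OCc3ccccc3)c(OCc3ccccc3)c1)CC2=O
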